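Numbering (germacrane): ring carbons C1–C10; five-membered lactone ring O–C6–C7–C11(=C13)–C12(=O); C14 is the ester carbon on C10, C15 the methyl on C4, and the methacrylate sits on O8.
Cuts, in retrosynthetic order: acyl–O8 and the mask on C11=C13; ring bond C1=C10 (intramolecular HWE); O–C6 and C7–C11 together (annulation with 2-bromoacrylic acid); C5–C6 (Heck) and C9–C10 (alkylation).
Enabling feature: the lactone carbinol carbon C6 is allylic to the trisubstituted C4=C5 bond. C4=C5–C6(O)–C7(C11) is therefore the 1,2-carbo-oxygenation pattern of a C4=C5–C6=C7 diene passing through an η3-allylpalladium unit over C4–C6, and one C3 acid delivers O, C12, C11 and C13 at once.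
Forward: fragments C1–C5 and C6–C10 are joined to a linear E,E-diene. The lactone ring closes first (step 8), its methylene is masked as the Me2NH adduct, the ten-membered ring closes second (step 11), then O8 is acylated and the methylene released.
Stereochemistry: C8 comes from (S)-but-3-ene-1,2-diol, C7 by 1,2-induction from C8, and C6 from C7 through syn carbopalladation and same-face C–O closure on the E C6=C7 bond. E C4=C5 comes from syn carboalumination and is kept by the syn-allyl geometry; C1=C10 comes from the E-selective HWE.

Key step: step 8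

Remark on the chemistry: 10, 11 and 13–16 are carried as epimer mixtures at C10, and 15–20 at C11. Both carbons become sp2 later, so these centres are left undefined in the SMILES.

Step 1
Reactants: 1 pent-4-yn-1-ol
Product: 3 (E)-5-iodo-4-methylpent-4-en-1-ol, via alkenylalane 2 (not isolated)
Conditions: AlMe3 (3 equiv), Cp2ZrCl2 (0.25 equiv), CH2Cl2, 0 °C to rt; I2, THF, −30 °C; aq. work-up
Reagents that add atoms: trimethylaluminium, C[Al](C)C; iodine, II
Why: Negishi zirconium-catalysed carboalumination adds CH3 (to C4) and aluminium (to C5) syn across the terminal alkyne and iodinolysis proceeds with retention, so the E geometry of C4=C5 and the C15 methyl group are set together.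

Step 2
Reactants: 3 (E)-5-iodo-4-methylpent-4-en-1-ol
Product: 4 (E)-5-iodo-4-methylpent-4-enal
Conditions: TEMPO (0.1 equiv), PhI(OAc)2 (1.1 equiv), CH2Cl2, rt
Reagents that add atoms: none
Why: The oxoammonium (TEMPO/PhI(OAc)2) oxidation of a primary alcohol stops at the aldehyde and leaves the alkenyl iodide untouched.

Step 3
Reactants: 4 (E)-5-iodo-4-methylpent-4-enal
Product: 5 (E)-1-iodo-5,5-dimethoxy-2-methylpent-1-ene
Conditions: HC(OMe)3, p-TsOH·H2O (cat.), MeOH, rt
Reagents that add atoms: trimethyl orthoformate, COC(OC)OC
Why: Acid-catalysed acetalisation with the orthoformate as water scavenger masks C1 so that aldehyde and phosphonate do not meet before step 11.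

Step 4
Reactants: 6 (S)-but-3-ene-1,2-diol
Product: 7 (S)-2-hydroxybut-3-en-1-yl 4-methylbenzenesulfonate
Conditions: TsCl (1.05 equiv), Bu2SnO (2 mol %), Et3N, CH2Cl2, 0 °C to rt
Reagents that add atoms: 4-toluenesulfonyl chloride, Cc1ccc(cc1)S(=O)(=O)Cl
Why: Bu2SnO-catalysed monosulfonylation activates the primary hydroxyl of the 1,2-diol through a stannylene acetal, and the C8 stereocentre from the chiral pool is not touched.

Step 5
Reactants: 7 (S)-2-hydroxybut-3-en-1-yl 4-methylbenzenesulfonate
Product: 8 (S)-2-[(tert-butyldimethylsilyl)oxy]but-3-en-1-yl 4-methylbenzenesulfonate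
Conditions: TBSCl, imidazole, DMF, rt
Reagents that add atoms: tert-butyldimethylsilyl chloride, CC(C)(C)[Si](C)(C)Cl
Why: Standard imidazole-promoted silylation blocks O8 against epoxide formation and installs the bulky group that later shields one face of the diene.

Step 6
Reactants: 8 (S)-2-[(tert-butyldimethylsilyl)oxy]but-3-en-1-yl 4-methylbenzenesulfonate; 9 methyl 2-(diethoxyphosphoryl)acetate
Product: 10 methyl (4R)-4-[(tert-butyldimethylsilyl)oxy]-2-(diethoxyphosphoryl)hex-5-enoate
Conditions: 9 (1.5 equiv), NaH (1.4 equiv), DMF, 0 °C; then 8, 75 °C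
Reagents that add atoms: none
Why: Malonate-type SN2 alkylation of the sodium phosphonoacetate at the primary carbon C9 forms C9–C10 without involving C8, and C10 arises as an inconsequential epimer mixture.

Step 7
Reactants: 5 (E)-1-iodo-5,5-dimethoxy-2-methylpent-1-ene; 10 methyl (4R)-4-[(tert-butyldimethylsilyl)oxy]-2-(diethoxyphosphoryl)hex-5-enoate
Product: 11 methyl (4R,5E,7E)-4-[(tert-butyldimethylsilyl)oxy]-2-(diethoxyphosphoryl)-11,11-dimethoxy-8-methylundeca-5,7-dienoate
Conditions: Pd(OAc)2 (10 mol %), Ag2CO3 (0.7 equiv), DMF, 45 °C, dark
Reagents that add atoms: none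
Why: In this Heck reaction the alkenylpalladium species from 5 adds to the unsubstituted alkene terminus C6 and syn β-hydride elimination of a C6 hydrogen gives the conjugated E C6=C7 bond with retention at C4=C5, while Ag2CO3 removes iodide and so suppresses re-addition of palladium hydride and migration toward C8.

Step 8
Reactants: 11 methyl (4R,5E,7E)-4-[(tert-butyldimethylsilyl)oxy]-2-(diethoxyphosphoryl)-11,11-dimethoxy-8-methylundeca-5,7-dienoate; 12 2-bromoacrylic acid
Product: 14 trans-α-methylene-γ-butyrolactone (6R,7S,8R), via allylpalladium carboxylate chelate 13 (not isolated)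
Conditions: Pd(OAc)2 (10 mol %), P(2-furyl)3 (25 mol %), Ag2CO3 (1.0 equiv), BHT (5 mol %), DMF, 60 °C, 12 (1.0 equiv) added over 8 h to 11 (1.2 equiv)
Reagents that add atoms: none
Why: Proposed new method: zerovalent palladium inserts into the C–Br bond of the 2-bromoacrylate, Ag2CO3 strips the bromide, and the cationic alkenylpalladium adds syn across the C6=C7 bond of 11 (C11 to C7, palladium to C6) to give an η3-allyl complex over C6–C5–C4 that the pendant carboxylate holds as chelate 13; C–O bond formation at C6 on the palladium-bearing face then releases 14 and zerovalent palladium. The closest known reaction type is the Larock heteroannulation of 1,3-dienes with halide-bearing carboxylic acids, phenols and anilines, established for terminal and cyclic dienes (whose cis-fused products show that a tethered nucleophile can bond on the palladium face) but not for an acyclic 1,4,4-trisubstituted diene with an allylic stereocentre. The only ring closed is the five-membered lactone, by 5-exo attack of the carboxylate oxygen on the secondary allyl terminus C6, attack at the tertiary terminus C4 needing a seven-membered ring. C7 is controlled by C8: with H8 in the diene plane the bulky, electron-withdrawing C8–OTBS bond stands anti to the forming C7–C11 bond (Felkin–Anh-type arrangement), so C11 enters on the face away from the silyl ether. C6 is controlled by C7 through the mechanism, since syn carbopalladation of the E C6=C7 bond followed by closure on the same face is a net syn addition and gives the trans-4,5-disubstituted lactone, which is also the less crowded closure and the more stable isomer, and C3 stays in the syn position of the allyl unit so that C4=C5 re-forms as E. The step needs regioselectivity for C7 over C4 (secured by the monosubstituted against the disubstituted diene terminus), chemoselectivity for the diene (secured because the enoate and the methacrylate are not yet present and 12 is fed slowly) and an intact phosphonoacetate C–H (secured by the weak, insoluble base).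

Step 9
Reactants: 14 trans-α-methylene-γ-butyrolactone (6R,7S,8R)
Product: 15 13-(dimethylamino)-11,13-dihydro lactone
Conditions: Me2NH (2 M in THF, 1.5 equiv), THF, 0 °C to rt
Reagents that add atoms: dimethylamine, CNC
Why: Aza-Michael addition to the exocyclic methylene, the standard reversible mask of α-methylene lactones, removes the conjugate acceptor that the C10 carbanion would otherwise attack through a six-membered ring in step 11.

Step 10
Reactants: 15 13-(dimethylamino)-11,13-dihydro lactone
Product: 16 seco-aldehyde
Conditions: AcOH–THF–H2O 3:1:1, 40 °C; aq. NaHCO3 work-up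
Reagents that add atoms: water, O
Why: Aqueous acetic acid hydrolyses the aliphatic dimethyl acetal much faster than it cleaves a secondary TBS ether, and the protonated amine stays in place.

Step 11
Reactants: 16 seco-aldehyde
Product: 17 ten-membered carbocycle as its 8-O-TBS ether
Conditions: LiCl (10 equiv), DBU (3 equiv), MeCN, 1 mM, slow addition of 16, rt to 40 °C
Reagents that add atoms: none
Why: In this intramolecular Horner–Wadsworth–Emmons olefination under Masamune–Roush conditions at high dilution, the trans-lactone and the E C4=C5 bond pre-orient the two arms, and the diethyl phosphonoacetate intrinsically places CO2Me trans to C2 (E), which is also the ring-cis and less strained geometry of the ten-membered ring.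

Step 12
Reactants: 17 ten-membered carbocycle as its 8-O-TBS ether
Product: 18 8-hydroxy macrocycle
Conditions: HF·pyridine, pyridine, THF, 0 °C to rt
Reagents that add atoms: none
Why: Buffered fluoride desilylation frees O8 without the basic conditions that could cause translactonisation to O8 or loss of the amine mask, and the electron-poor C1=C10 bond disfavours acid-induced transannular cyclisation.

Step 13
Reactants: 18 8-hydroxy macrocycle
Product: 19 8-O-methacrylate of the masked lactone
Conditions: methacrylic anhydride (3 equiv), Et3N, DMAP (0.3 equiv), CH2Cl2, 0 °C to rt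
Reagents that add atoms: methacrylic anhydride, C=C(C)C(=O)OC(=O)C(C)=C
Why: DMAP-catalysed acylation esterifies the secondary alcohol with retention at C8, and the tertiary amine cannot be acylated.

Step 14
Reactants: 19 8-O-methacrylate of the masked lactone
Product: 21 target CNP0317149.1, via trimethylammonium iodide 20 (not isolated)
Conditions: MeI (10 equiv), THF, rt; evaporate; NaHCO3, H2O–CH2Cl2, rt
Reagents that add atoms: iodomethane, CI (its atoms are carried by 20 only)
Why: Quaternisation followed by mild E1cB (Hofmann-type) elimination of trimethylamine is the standard release of an α-methylene lactone from its Mannich-type adduct and touches none of the three stereocentres or the other esters.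

Compound list
1 | pent-4-yn-1-ol | C#CCCCO | starting material
2 | alkenylalane: dimethylaluminium alkoxide of (E)-5-(dimethylalumanyl)-4-methylpent-4-en-1-ol | C[Al](C)OCCC/C(C)=C/[Al](C)C | intermediate
3 | (E)-5-iodo-4-methylpent-4-en-1-ol | OCCC/C(C)=C/I | intermediate
4 | (E)-5-iodo-4-methylpent-4-enal | O=CCC/C(C)=C/I | intermediate
5 | (E)-1-iodo-5,5-dimethoxy-2-methylpent-1-ene | COC(OC)CC/C(C)=C/I | intermediate
6 | (S)-but-3-ene-1,2-diol | C=C[C@H](O)CO | starting material
7 | (S)-2-hydroxybut-3-en-1-yl 4-methylbenzenesulfonate | C=C[C@H](O)COS(=O)(=O)c1ccc(C)cc1 | intermediate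
8 | (S)-2-[(tert-butyldimethylsilyl)oxy]but-3-en-1-yl 4-methylbenzenesulfonate | C=C[C@H](O[Si](C)(C)C(C)(C)C)COS(=O)(=O)c1ccc(C)cc1 | intermediate
9 | methyl 2-(diethoxyphosphoryl)acetate | CCOP(=O)(CC(=O)OC)OCC | starting material
10 | methyl (4R)-4-[(tert-butyldimethylsilyl)oxy]-2-(diethoxyphosphoryl)hex-5-enoate (C2 epimers) | C=C[C@H](O[Si](C)(C)C(C)(C)C)CC(C(=O)OC)P(=O)(OCC)OCC | intermediate
11 | methyl (4R,5E,7E)-4-[(tert-butyldimethylsilyl)oxy]-2-(diethoxyphosphoryl)-11,11-dimethoxy-8-methylundeca-5,7-dienoate | COC(OC)CC/C(C)=C/C=C/[C@H](O[Si](C)(C)C(C)(C)C)CC(C(=O)OC)P(=O)(OCC)OCC | intermediate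
12 | 2-bromoacrylic acid | C=C(Br)C(=O)O | starting material
13 | allylpalladium carboxylate chelate, drawn as the C6-σ-bonded six-membered palladacycle with the phosphine omitted (η3 over C6–C5–C4 in solution); palladium on the C6 face that later carries O | COC(OC)CC/C(C)=C/[C@H]1[Pd]OC(=O)C(=C)[C@@H]1[C@H](O[Si](C)(C)C(C)(C)C)CC(C(=O)OC)P(=O)(OCC)OCC | intermediate
14 | trans-α-methylene-γ-butyrolactone (6R,7S,8R; same spatial arrangement as in 21): C6 bears the (E)-5,5-dimethoxy-2-methylpent-1-enyl chain, C7 the (1R)-1-(TBSO)-3-(diethoxyphosphoryl)-4-methoxy-4-oxobutyl chain | COC(OC)CC/C(C)=C/[C@H]1OC(=O)C(=C)[C@@H]1[C@H](O[Si](C)(C)C(C)(C)C)CC(C(=O)OC)P(=O)(OCC)OCC | intermediate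
15 | 13-(dimethylamino)-11,13-dihydro lactone (Me2NH adduct of 14) | COC(OC)CC/C(C)=C/[C@H]1OC(=O)C(CN(C)C)[C@@H]1[C@H](O[Si](C)(C)C(C)(C)C)CC(C(=O)OC)P(=O)(OCC)OCC | intermediate
16 | seco-aldehyde (C1 aldehyde of 15) | O=CCC/C(C)=C/[C@H]1OC(=O)C(CN(C)C)[C@@H]1[C@H](O[Si](C)(C)C(C)(C)C)CC(C(=O)OC)P(=O)(OCC)OCC | intermediate
17 | ten-membered carbocycle, 8-O-TBS ether (E ring-cis C1=C10 with CO2Me trans to C2, E C4=C5, trans-fused lactone, 6R,7S,8R) | CC(C)(C)[Si](C)(C)O[C@@H]1C/C(C(=O)OC)=C\CC/C(C)=C/[C@H]2OC(=O)C(CN(C)C)[C@@H]21 | intermediate
18 | 8-hydroxy macrocycle (6R,7R,8R), 13-dimethylamino mask in place | O[C@@H]1C/C(C(=O)OC)=C\CC/C(C)=C/[C@H]2OC(=O)C(CN(C)C)[C@@H]21 | intermediate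
19 | 8-O-methacrylate of the masked lactone | C=C(C)C(=O)O[C@@H]1C/C(C(=O)OC)=C\CC/C(C)=C/[C@H]2OC(=O)C(CN(C)C)[C@@H]21 | intermediate
20 | trimethylammonium iodide of 19 | C=C(C)C(=O)O[C@@H]1C/C(C(=O)OC)=C\CC/C(C)=C/[C@H]2OC(=O)C(C[N+](C)(C)C)[C@@H]21.[I-] | intermediate
21 | methyl (1(10)E,4E,6R,7R,8R)-8-(methacryloyloxy)-12-oxo-6,12-epoxygermacra-1(10),4,11(13)-trien-14-oate (CNP0317149.1) | C=C(C)C(=O)O[C@@H]1C/C(C(=O)OC)=C\CC/C(C)=C/[C@H]2OC(=O)C(=C)[C@@H]21 | target

Total step count: 14. Longest linear sequence: 11 (steps 4–14 from 6; equally steps 1–3 and 7–14 from 1).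

Steps most likely to fail

1. Step 8.
- Insertion into the hindered internal diene may be slow. Self-consumption of the bromoacrylate (oligomerisation, dehydrobromination) or a second Heck reaction at the newly formed exocyclic methylene could then take over.
- Facial selectivity at C7 may be poor.
- Closure on the face away from palladium, or syn/anti exchange in the allyl unit, may erode the trans relationship or the E geometry.
- The phosphonate carbon may add in conjugate fashion to the new acceptor.

2. Step 11. Oligomerisation may compete with closure of the strained ten-membered ring, the alkene geometry may be poorly controlled, and the aldehyde may enolise under the base.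

Fallback, from 15 back to 17: ring-closing metathesis. HWE reaction of 15 with aqueous formaldehyde (K2CO3, THF) should convert the phosphonoacetate into the 2-substituted acrylate F1. Acetal hydrolysis as in step 10 should give the acrylate aldehyde F2, and Wittig methylenation (Ph3P=CH2, THF, −78 °C) should give the metathesis diene F3. After protonation of the amine with camphorsulfonic acid, second-generation Hoveyda–Grubbs catalyst in hot dilute toluene should close C1=C10 in its ring-cis form and give 17.

3. Step 7. β-Hydride elimination toward C8 would lose the stereocentre through enol ether formation. Branched insertion, or palladium hydride migration along the new diene, may also occur.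

Fallback, from 10 and 5 back to 11: Suzuki–Miyaura coupling. Cross metathesis of 10 with vinylboronic acid pinacol ester (second-generation Hoveyda–Grubbs catalyst, CH2Cl2, 40 °C) should give the (E)-alkenylboronic acid pinacol ester F4. Coupling of F4 with 5 (PdCl2(dppf), K3PO4, DMF–H2O, rt) should proceed with retention at both alkenes.

Further compounds
F1 | step 11 | 2-substituted acrylate | COC(OC)CC/C(C)=C/[C@H]1OC(=O)C(CN(C)C)[C@@H]1[C@H](O[Si](C)(C)C(C)(C)C)CC(=C)C(=O)OC
F2 | step 11 | acrylate aldehyde | O=CCC/C(C)=C/[C@H]1OC(=O)C(CN(C)C)[C@@H]1[C@H](O[Si](C)(C)C(C)(C)C)CC(=C)C(=O)OC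
F3 | step 11 | metathesis diene | C=CCC/C(C)=C/[C@H]1OC(=O)C(CN(C)C)[C@@H]1[C@H](O[Si](C)(C)C(C)(C)C)CC(=C)C(=O)OC
F4 | step 7 | (E)-alkenylboronic acid pinacol ester | CC1(C)OB(/C=C/[C@H](O[Si](C)(C)C(C)(C)C)CC(C(=O)OC)P(=O)(OCC)OCC)OC1(C)C
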